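**Plan**

- Numbering used throughout: C1 lactone C=O, C2 CH2, C3 CH–OO, C4 C(CH3)–O(lactone), C5 ring CH2, C6 C(CH3)–OO, C7–C22 chain (ring locants in the systematic names: C3 = 7a, C4 = 4a, C5 = 4, C6 = 3).
- Enabling feature: the 1,2-dioxane and the γ-lactone share the C3–C4 bond; the O–O bridge runs from C3, which is β to the lactone carbonyl C1, to quaternary C6, which is α to C7, and a single CH2 (C5) joins C6 to the lactone γ-carbon C4.
- Retrosynthesis: C7–C8 is cut first (alkene reduction, then Wittig olefination) to the bicyclic C6 carbaldehyde; C4–C5, C6–O and O–C3 are then cut in one operation, which leaves α-angelica lactone, methacrolein and O2.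
- Forward: the lactone ring is bought; the dioxane ring is closed onto it in a one-pot amine-catalysed sequence (vinylogous Michael addition, enamine oxygenation with singlet oxygen, oxa-Michael closure); the C15 unit is then joined at C7 and the alkene saturated.
- Stereochemistry: C4 and C6 come from the chiral primary amine catalyst, C3 follows from C4 through the only possible (cis) ring fusion, and no later step touches a stereocentre.

Key step: step 1

Assumption: one of the two pseudoenantiomeric cinchona amines is taken to give the (4S,6S) aldehyde drawn here; it is chosen by trial.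

**Route**

Step 1
Reactants: 1 α-angelica lactone (5-methylfuran-2(3H)-one); 2 methacrolein (2-methylprop-2-enal); 3 dioxygen
Product: 7 (3S,4aS,7aS)-3,4a-dimethyl-6-oxohexahydrofuro[3,2-c][1,2]dioxine-3-carbaldehyde (cis-fused dioxane–lactone; CHO on C6 trans to the C4 methyl group), via catalyst-bound enamine 4 (not isolated), via butenolide aldehyde 5 (not isolated), via hydroperoxy aldehyde 6 (not isolated)
Conditions: 1 (1.0 equiv), 2 (1.5 equiv), 9-amino-9-deoxy-epi-quinine or 9-amino-9-deoxy-epi-quinidine (20 mol%, whichever pseudoenantiomer delivers 7), CF3CO2H (30 mol%), CH2Cl2, 0 °C to rt, Ar, dark; then tetraphenylporphyrin (1 mol%), O2 (1 atm), white LED, 0 °C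
Reagents that add atoms: dioxygen (3), O=O
Why: Proposed new method: the primary amine turns 2 into an iminium ion and the quinuclidine, acting as base, delivers the dienolate of 1 through its γ-carbon to the unsubstituted β-carbon (C4–C5), giving enamine 4, which rests as aldehyde 5 until 1 is used up; the closest known reaction type is the amine-catalysed direct vinylogous Michael addition of α-angelica lactone to enals and enones. Under O2 and light 5 returns to the N–H enamine 4, which takes up singlet oxygen at C6 in an ene-type process (C6–O), and hydrolysis of the resulting α-hydroperoxy imine frees 6; the closest known reaction types are the amine-catalysed α-oxygenation of aldehydes with singlet oxygen and the primary-amine α-functionalisation of α-branched aldehydes. The 1,2-dioxane then closes by 6-exo-trig oxa-Michael addition of the hydroperoxide to butenolide carbon C3 (O–C3), a closure known for hydroperoxides tethered to butenolides. C4 is set by the catalyst, whose quinuclidinium ion holds the dienolate so that one of its faces meets the iminium ion; C6 is set by the catalyst-shielded face of enamine 4, on which both C6–H epimers of 5 converge; C3 is set by C4, because the three-atom tether reaches only the butenolide face that gives the cis-fused bicycle. The step needs γ- rather than α-attack of the dienolate, which the methyl-bearing γ-terminus and the conjugation regained in the butenolide secure, and oxygenation of the enamine rather than of 1 or its dienolate, which is secured by admitting oxygen and light only after 1 has been consumed.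

Step 2
Reactants: 8 1-bromopentadecane
Product: 9 pentadecyl(triphenyl)phosphonium bromide
Conditions: PPh3 (0.95 equiv), MeCN, reflux; salt washed with Et2O
Reagents that add atoms: triphenylphosphine, c1ccc(cc1)P(c1ccccc1)c1ccccc1
Why: SN2 alkylation of triphenylphosphine by the unhindered primary bromide gives the Wittig salt, and the slight deficit of phosphine together with the ether wash keeps free PPh3, a reductant for peroxides, out of step 3.

Step 3
Reactants: 7 bicyclic C6 carbaldehyde; 9 pentadecyl(triphenyl)phosphonium bromide
Product: 11 (3S,4aS,7aS)-3-[(1Z)-hexadec-1-en-1-yl]-3,4a-dimethyl-4,4a,7,7a-tetrahydrofuro[3,2-c][1,2]dioxin-6(3H)-one, via pentadecylidene(triphenyl)phosphorane 10 (not isolated)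
Conditions: 9 (1.15 equiv), NaN(SiMe3)2 (1.1 equiv), THF, 0 °C; then 7, −78 °C to 0 °C
Reagents that add atoms: none
Why: Lithium-free Wittig olefination of the non-enolisable α-quaternary aldehyde by the non-stabilised ylide should be fast at −78 °C, where the ylide is expected neither to deprotonate the lactone nor to attack the dialkyl peroxide, and should give mainly the Z-alkene (C7=C8) without touching a stereocentre.

Step 4
Reactants: 11 Z-alkene
Product: 12 (3R,4aS,7aS)-3-hexadecyl-3,4a-dimethyl-4,4a,7,7a-tetrahydrofuro[3,2-c][1,2]dioxin-6(3H)-one (target; the descriptor at C6 changes from S to R only because the CIP priorities change)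
Conditions: KO2CN=NCO2K (excess, in portions), AcOH, CH2Cl2/MeOH, 0 °C to rt
Reagents that add atoms: none
Why: Diimide reduction transfers H2 to the C7=C8 alkene in a concerted syn addition and should leave the O–O bond, the lactone and all three stereocentres untouched, which hydrogenation over palladium would not.

**Compound list**

1 | α-angelica lactone (5-methylfuran-2(3H)-one) | CC1=CCC(=O)O1 | starting material
2 | methacrolein (2-methylprop-2-enal) | C=C(C)C=O | starting material
3 | dioxygen | O=O | starting material
4 | (E)-enamine of 5 with the catalyst: 9-amino-9-deoxy-epi-quinine or 9-amino-9-deoxy-epi-quinidine, N-substituted by (1E)-2-methyl-3-[(2S)-2-methyl-5-oxo-2,5-dihydrofuran-2-yl]prop-1-en-1-yl (configuration of the catalyst not encoded in the SMILES) | C=CC1CN2CCC1CC2C(N/C=C(\C)C[C@]3(C)OC(=O)C=C3)c4ccnc5ccc(OC)cc45 | intermediate (not isolated)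
5 | 2-methyl-3-[(2S)-2-methyl-5-oxo-2,5-dihydrofuran-2-yl]propanal, both C6 epimers | O=CC(C)C[C@]1(C)OC(=O)C=C1 | intermediate (not isolated)
6 | (2S)-2-hydroperoxy-2-methyl-3-[(2S)-2-methyl-5-oxo-2,5-dihydrofuran-2-yl]propanal | O=C[C@@](C)(OO)C[C@]1(C)OC(=O)C=C1 | intermediate (not isolated)
7 | (3S,4aS,7aS)-3,4a-dimethyl-6-oxohexahydrofuro[3,2-c][1,2]dioxine-3-carbaldehyde | O=C[C@]1(C)C[C@]2(C)OC(=O)C[C@@H]2OO1 | intermediate
8 | 1-bromopentadecane | CCCCCCCCCCCCCCCBr | starting material
9 | pentadecyl(triphenyl)phosphonium bromide | CCCCCCCCCCCCCCC[P+](c1ccccc1)(c1ccccc1)c1ccccc1.[Br-] | intermediate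
10 | pentadecylidene(triphenyl)phosphorane | CCCCCCCCCCCCCCC=P(c1ccccc1)(c1ccccc1)c1ccccc1 | intermediate (not isolated)
11 | (3S,4aS,7aS)-3-[(1Z)-hexadec-1-en-1-yl]-3,4a-dimethyl-4,4a,7,7a-tetrahydrofuro[3,2-c][1,2]dioxin-6(3H)-one | CCCCCCCCCCCCCC/C=C\[C@]1(C)C[C@]2(C)OC(=O)C[C@@H]2OO1 | intermediate
12 | (3R,4aS,7aS)-3-hexadecyl-3,4a-dimethyl-4,4a,7,7a-tetrahydrofuro[3,2-c][1,2]dioxin-6(3H)-one | CCCCCCCCCCCCCCCC[C@]1(C)C[C@]2(C)OC(=O)C[C@@H]2OO1 | target

**Step count**

Total: 4 steps (steps 1 and 2 run in parallel). Longest linear sequence: 3 steps (1, 3, 4).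

**Steps most likely to fail**

Step 1 (bears the label "Proposed new method:"). Three processes threaten it: [2+2] addition of singlet oxygen to the enamine with cleavage of the C6=C7 bond, fragmentation of the α-hydroperoxy aldehyde before the oxa-Michael closure, and poor facial selectivity of the oxygenation at C6; photooxidation of the catalyst amine would in addition stall turnover. The fallback uses known chemistry and puts the chain on before any O–O bond exists. It sets out from butenolide aldehyde 5, isolated after the dark phase of step 1 (a vinylogous Michael addition of known type), and from bromide 8. Aldehyde 5 is converted (Tf2O, 2,6-di-tert-butyl-4-methylpyridine, CH2Cl2) into enol triflate F1. Negishi coupling (Pd(PPh3)4, THF) with pentadecylzinc bromide F2, made from 8 with Zn dust and LiCl, gives trisubstituted alkene F3. Mukaiyama–Isayama hydroperoxysilylation (Co(thd)2 with thd = 2,2,6,6-tetramethylheptane-3,5-dionate, O2, Et3SiH, ClCH2CH2Cl) places the tertiary peroxide at C6 as triethylsilyl peroxide F4. Fluoride desilylation (Bu4NF, AcOH, THF) frees hydroperoxide F5, and amine-mediated oxa-Michael closure (Et2NH, CF3CH2OH) gives 12 together with its C6 epimer F6, which is removed by chromatography. The fallback rejoins the route at 12 and bypasses steps 3 and 4; its cost is the loss of catalyst control at C6.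

Step 3. The basic ylide may deprotonate C2 and expel the peroxide from C3 (reversal of the ring closure) or attack the O–O bond, and addition to the neopentyl-type aldehyde may be slow. The fallback replaces the phosphorane by a sulfonyl carbanion generated in the presence of the aldehyde, so that no free base builds up (Julia–Kocienski olefination). It sets out from 8 and 7: bromide 8 is S-alkylated with 1-phenyl-1H-tetrazole-5-thiol (K2CO3, acetone) to sulfide F7 and oxidised (H2O2, (NH4)6Mo7O24, EtOH) to sulfone F8. Addition of KN(SiMe3)2 to a mixture of F8 and 7 (1,2-dimethoxyethane, −60 °C) should give, after Smiles rearrangement and loss of SO2, the E-alkene F9, which is reduced under the conditions of step 4 and so rejoins the route at 12.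

Step 4. Saturation of the cis-alkene next to quaternary C6 may stall while diimide disproportionates. The fallback sets out from 11 and changes the reductant to hydrogen on platinum: H2 (1 atm), PtO2, EtOAc, rt, stopped after one equivalent of uptake, relying on hydrogenolysis of the hindered dialkyl peroxide being slower than saturation of the disubstituted alkene. It gives 12 directly and forms no new compound (F0).

**Further compounds**

F1 | step 1 | 2-methyl-3-[(2S)-2-methyl-5-oxo-2,5-dihydrofuran-2-yl]prop-1-en-1-yl trifluoromethanesulfonate (E/Z mixture) | CC(=COS(=O)(=O)C(F)(F)F)C[C@]1(C)OC(=O)C=C1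
F2 | step 1 | pentadecylzinc bromide | CCCCCCCCCCCCCCC[Zn]Br
F3 | step 1 | (5S)-5-methyl-5-(2-methyloctadec-2-en-1-yl)furan-2(5H)-one (E/Z mixture) | CCCCCCCCCCCCCCCC=C(C)C[C@]1(C)OC(=O)C=C1
F4 | step 1 | (5S)-5-methyl-5-{2-methyl-2-[(triethylsilyl)peroxy]octadecyl}furan-2(5H)-one (both C6 epimers) | CCCCCCCCCCCCCCCCC(C)(OO[Si](CC)(CC)CC)C[C@]1(C)OC(=O)C=C1
F5 | step 1 | (5S)-5-(2-hydroperoxy-2-methyloctadecyl)-5-methylfuran-2(5H)-one (both C6 epimers) | CCCCCCCCCCCCCCCCC(C)(OO)C[C@]1(C)OC(=O)C=C1
F6 | step 1 | (3S,4aS,7aS)-3-hexadecyl-3,4a-dimethyl-4,4a,7,7a-tetrahydrofuro[3,2-c][1,2]dioxin-6(3H)-one (C6 epimer of 12) | CCCCCCCCCCCCCCCC[C@@]1(C)C[C@]2(C)OC(=O)C[C@@H]2OO1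
F7 | step 3 | 5-(pentadecylsulfanyl)-1-phenyl-1H-tetrazole | CCCCCCCCCCCCCCCSc1nnnn1-c1ccccc1
F8 | step 3 | 5-(pentadecylsulfonyl)-1-phenyl-1H-tetrazole | CCCCCCCCCCCCCCCS(=O)(=O)c1nnnn1-c1ccccc1
F9 | step 3 | (3S,4aS,7aS)-3-[(1E)-hexadec-1-en-1-yl]-3,4a-dimethyl-4,4a,7,7a-tetrahydrofuro[3,2-c][1,2]dioxin-6(3H)-one | CCCCCCCCCCCCCC/C=C/[C@]1(C)C[C@]2(C)OC(=O)C[C@@H]2OO1
F0 | step 4 | none | none
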